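Cuts: after the two benzyl ethers, ring A of the apigenin unit is opened at C7–C8 and C5–C6. This gives a 6-aryl-2-methyl-4-pyranone-3-carboxylate (O1, C2–C4, C4a, C8a; CH3 = C8, CO2Me = C5) and an aryloxyacetate (C6, C7, ether O) that already carries the genkwanin flavone.
Enabling feature: C6 holds the diaryl ether oxygen between the C5 and C7 hydroxyls, so C5–C6–C7 is the bis-enol form of a 2-aryloxy-1,3-dicarbonyl unit. Ring A (C4a, C5, C6, C7, C8, C8a) can therefore be closed around ArO–CH2–C(=O) on a pyranone that already owns O1 and C4, and the hindered C6–O bond is bought as an ordinary alkyl aryl ether.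
Further cuts: the genkwanin flavone goes back through its 2'-hydroxychalcone to an acetophenone and an aldehyde. The pyranone goes back through O1–C2 (flavone numbering) to an acylated acetoacetate and an arylpropiolic acid.
Ring order forward: ring C of the genkwanin unit; separately the monocyclic 4-pyranone (future ring C of the apigenin unit); then union of the halves and closure of carbocyclic ring A in one operation; last, double debenzylation.
Stereochemistry: none to set, since neocryptomerin has no stereogenic unit. The E alkene of the chalcone arises under thermodynamic control and disappears when the flavone forms.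
Key step: step 9

Remark: the tricarbonyl ester of step 7 and the open ketone of step 9 are drawn as keto tautomers, although both should be largely enolised. The CH of the tricarbonyl ester is configurationally labile and carries no stereochemical information.

Step 1
Reactants: 1 2',6'-dihydroxy-4'-methoxyacetophenone
Product: 2 2'-benzyloxy-6'-hydroxy-4'-methoxyacetophenone
Conditions: BnBr (1.05 equiv), K2CO3 (1.1 equiv), acetone, reflux
Reagents that add atoms: benzyl bromide BrCc1ccccc1
Why: Williamson etherification of one of two equivalent phenols, after which the remaining OH is held in a strong hydrogen bond to the acetyl group and should react much more slowly, so the reaction should stop at the monoether.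

Step 2
Reactants: 2 2'-benzyloxy-6'-hydroxy-4'-methoxyacetophenone; 3 (4-formylphenoxy)acetic acid
Product: 4 (E)-{4-[3-(2-benzyloxy-6-hydroxy-4-methoxyphenyl)-3-oxoprop-1-enyl]phenoxy}acetic acid (chalcone acid)
Conditions: KOH (6 equiv), EtOH–H2O, rt; then aq. HCl
Reagents that add atoms: none
Why: Claisen–Schmidt condensation in which the methyl ketone enolate adds to the non-enolisable aldehyde and E1cB dehydration gives the conjugated, thermodynamically preferred E enone, while the acid travels as its inert carboxylate.

Step 3
Reactants: 4 chalcone acid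
Product: 5 [4-(5-benzyloxy-7-methoxy-4-oxo-4H-chromen-2-yl)phenoxy]acetic acid (flavone acid)
Conditions: I2 (10 mol %), DMSO, 120 °C
Reagents that add atoms: none
Why: Iodine/DMSO oxidative cyclisation of a 2'-hydroxychalcone (6-endo-trig oxa-Michael closure of ring C, alpha-iodination, loss of HI, re-oxidation of HI by DMSO) is the standard entry to 5,7-dialkoxyflavones, and the catalytic iodine loading keeps the HI level low for the benzyl ether.

Step 4
Reactants: 5 flavone acid
Product: 6 methyl [4-(5-benzyloxy-7-methoxy-4-oxo-4H-chromen-2-yl)phenoxy]acetate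
Conditions: MeI (1.2 equiv), K2CO3 (1.2 equiv), DMF, rt
Reagents that add atoms: iodomethane CI
Why: SN2 O-alkylation of the carboxylate under acid-free conditions, with no free phenol left to compete and no risk to the acid-sensitive peri benzyl ether.

Step 5
Reactants: 7 1-benzyloxy-4-ethynylbenzene
Product: 8 3-(4-benzyloxyphenyl)propiolic acid
Conditions: n-BuLi (1.05 equiv), THF, −78 °C; CO2; aq. HCl
Reagents that add atoms: carbon dioxide O=C=O
Why: Carboxylation of a lithium acetylide, in which the terminal alkyne proton is by far the most acidic site and the benzylic ether position is untouched at −78 °C.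

Step 6
Reactants: 8 3-(4-benzyloxyphenyl)propiolic acid
Product: 9 3-(4-benzyloxyphenyl)propioloyl chloride (crude, used at once)
Conditions: (COCl)2 (1.2 equiv), DMF (cat.), CH2Cl2, 0 °C to rt; evaporation
Reagents that add atoms: oxalyl chloride ClC(=O)C(=O)Cl
Why: Acid chloride formation through the catalytic Vilsmeier-type chloroiminium species proceeds cold and without heating in HCl, which should avoid hydrochlorination of the triple bond.

Step 7
Reactants: 9 3-(4-benzyloxyphenyl)propioloyl chloride; 10 methyl acetoacetate
Product: 11 methyl 2-acetyl-5-(4-benzyloxyphenyl)-3-oxopent-4-ynoate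
Conditions: MgCl2 (1 equiv), pyridine (2 equiv), CH2Cl2, 0 °C; then 9, 0 °C to rt; cold dilute HCl wash
Reagents that add atoms: none
Why: Soft-enolisation C-acylation of a beta-ketoester, in which the chelated magnesium enolate blocks both oxygens and directs the acid chloride to carbon, and the product is protected as its own magnesium chelate until work-up.

Step 8
Reactants: 11 methyl 2-acetyl-5-(4-benzyloxyphenyl)-3-oxopent-4-ynoate
Product: 12 methyl 6-(4-benzyloxyphenyl)-2-methyl-4-oxo-4H-pyran-3-carboxylate
Conditions: p-TsOH·H2O (10 mol %), toluene, 80 °C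
Reagents that add atoms: none
Why: Acid-promoted 6-endo-dig oxa-Michael cyclisation of an acetylenic beta-diketone to a gamma-pyranone, a pure isomerisation in which the acetyl enol oxygen adds to the alkyne carbon whose developing positive charge is stabilised by the 4-alkoxyphenyl group.

Step 9
Reactants: 6 methyl [4-(5-benzyloxy-7-methoxy-4-oxo-4H-chromen-2-yl)phenoxy]acetate; 12 methyl 6-(4-benzyloxyphenyl)-2-methyl-4-oxo-4H-pyran-3-carboxylate
Product: 14 5-O,4'''-O-dibenzylneocryptomerin (6-[4-(5-benzyloxy-7-methoxy-4-oxo-4H-chromen-2-yl)phenoxy]-2-(4-benzyloxyphenyl)-5,7-dihydroxy-4H-chromen-4-one), via aryloxymethyl ketone 13 (not isolated)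
Conditions: 12 (1.5 equiv), LiN(SiMe3)2 (1.6 equiv), THF, −78 °C; 6 (1 equiv); then LiN(SiMe3)2 (3 equiv), −78 °C to rt; AcOH quench
Reagents that add atoms: none
Why: Proposed new method: LiN(SiMe3)2 deprotonates the 2-methyl group of 12, whose anion is delocalised through C2=C3 into both the C4 ketone and the C3 ester, and this extended enolate attacks the inductively activated ester of 6 through its exocyclic carbon (Claisen acylation, new C7–C8 bond, first methoxide lost) to give 13 as its enolate. The extra base then reaches the ArO–CH2 position, and that carbon adds to the adjacent C3 ester in a 6-(enolendo)-exo-trig Dieckmann closure (new C5–C6 bond), after which loss of the second methoxide and double enolisation deliver carbocyclic ring A as a phloroglucinol-type bis-phenoxide, an aromatisation that makes the sequence irreversible. The closest known reaction types are the lateral metalation–acylation of 2-methyl-4-pyranones and the base-induced Claisen-type cyclisation of 2-(2-oxoalkyl)benzoates and related polyketide chains onto an ortho ester to give 1,3-dihydroxyarenes; running the two in tandem on a pyranone-3-carboxylate, with an aryloxyacetate that carries a flavone, has no direct precedent. No stereocentre is created. The 6-aryloxy (not 8-aryloxy) pattern is built in, because the heterocycle with O1 and C8a exists before ring A does and no cyclisation has to choose between two ortho phenols, while closure onto C4 instead of the ester would demand a bicyclo[3.3.1] frame with a bridgehead C2=C3 alkene. Chemoselectivity is secured by forming the anion of 12 before 6 is added (less enolisation and self-condensation of 6), by a hindered silylamide that neither adds to nor metalates the electron-rich flavone of 6, and by the reversibility of the competing O-acylation to an enol lactone in the presence of LiOMe, which lets that material drain to the aromatic product.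

Step 10
Reactants: 14 5-O,4'''-O-dibenzylneocryptomerin
Product: 15 neocryptomerin
Conditions: H2 (1 atm), 10% Pd/C, THF–MeOH, rt
Reagents that add atoms: none
Why: Catalytic hydrogenolysis cleaves both aryl benzyl ethers under neutral conditions that leave the diaryl ether, the methyl ether and the flavone C2=C3 bonds intact and give no opening for an acid-induced Wessely–Moser shift of the 6-aryloxy group to C8.

Compound list
1 | 2',6'-dihydroxy-4'-methoxyacetophenone | CC(=O)c1c(O)cc(OC)cc1O | starting material
2 | 2'-benzyloxy-6'-hydroxy-4'-methoxyacetophenone | CC(=O)c1c(O)cc(OC)cc1OCc1ccccc1 | intermediate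
3 | (4-formylphenoxy)acetic acid | O=Cc1ccc(OCC(=O)O)cc1 | starting material
4 | (E)-{4-[3-(2-benzyloxy-6-hydroxy-4-methoxyphenyl)-3-oxoprop-1-enyl]phenoxy}acetic acid | COc1cc(O)c(C(=O)/C=C/c2ccc(OCC(=O)O)cc2)c(OCc2ccccc2)c1 | intermediate
5 | [4-(5-benzyloxy-7-methoxy-4-oxo-4H-chromen-2-yl)phenoxy]acetic acid | OC(=O)COc1ccc(-c2cc(=O)c3c(OCc4ccccc4)cc(OC)cc3o2)cc1 | intermediate
6 | methyl [4-(5-benzyloxy-7-methoxy-4-oxo-4H-chromen-2-yl)phenoxy]acetate | COC(=O)COc1ccc(-c2cc(=O)c3c(OCc4ccccc4)cc(OC)cc3o2)cc1 | intermediate
7 | 1-benzyloxy-4-ethynylbenzene | C#Cc1ccc(OCc2ccccc2)cc1 | starting material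
8 | 3-(4-benzyloxyphenyl)propiolic acid | OC(=O)C#Cc1ccc(OCc2ccccc2)cc1 | intermediate
9 | 3-(4-benzyloxyphenyl)propioloyl chloride | ClC(=O)C#Cc1ccc(OCc2ccccc2)cc1 | intermediate
10 | methyl acetoacetate | COC(=O)CC(C)=O | starting material
11 | methyl 2-acetyl-5-(4-benzyloxyphenyl)-3-oxopent-4-ynoate (keto form, labile CH) | COC(=O)C(C(C)=O)C(=O)C#Cc1ccc(OCc2ccccc2)cc1 | intermediate
12 | methyl 6-(4-benzyloxyphenyl)-2-methyl-4-oxo-4H-pyran-3-carboxylate | COC(=O)c1c(C)oc(-c2ccc(OCc3ccccc3)cc2)cc1=O | intermediate
13 | methyl 6-(4-benzyloxyphenyl)-2-{3-[4-(5-benzyloxy-7-methoxy-4-oxo-4H-chromen-2-yl)phenoxy]-2-oxopropyl}-4-oxo-4H-pyran-3-carboxylate (open aryloxymethyl ketone, not isolated) | COC(=O)c1c(CC(=O)COc2ccc(-c3cc(=O)c4c(OCc5ccccc5)cc(OC)cc4o3)cc2)oc(-c2ccc(OCc3ccccc3)cc2)cc1=O | intermediate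
14 | 5-O,4'''-O-dibenzylneocryptomerin | COc1cc(OCc2ccccc2)c2c(=O)cc(-c3ccc(Oc4c(O)cc5oc(-c6ccc(OCc7ccccc7)cc6)cc(=O)c5c4O)cc3)oc2c1 | intermediate
15 | neocryptomerin | COc1cc(O)c2c(=O)cc(-c3ccc(Oc4c(O)cc5oc(-c6ccc(O)cc6)cc(=O)c5c4O)cc3)oc2c1 | target

Total step count: 10.
Longest linear sequence: 6 steps (1–4, 9, 10; the arm 5–8, 9, 10 is equally long).

Steps most likely to fail

1. Step 9.
- What may go wrong: proton transfer from the ArO–CH2 group of 6 to the lateral anion, followed by self-condensation of the ester. The sequence may also stop after the first acylation and divert into O-acylation on the C3 ester. Liberated methoxide may open the pyranone.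
- Fallback (known chemistry; sets out from 2, comes back at 15): the de novo ring is given up and the C6–O bond is made by nucleophilic aromatic substitution on a finished flavone.
- Purchased scutellarein is benzylated at its two most acidic phenols (BnBr, 2 equiv, K2CO3, DMF, rt) to 7,4'-di-O-benzylscutellarein F1.
- Under argon the 6-phenoxide of F1, whose 5-OH stays chelated to the carbonyl, displaces fluoride from 4-fluorobenzaldehyde (K2CO3, DMF, 110 °C). This gives 4-{[7-benzyloxy-2-(4-benzyloxyphenyl)-5-hydroxy-4-oxo-4H-chromen-6-yl]oxy}benzaldehyde F2.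
- Claisen–Schmidt condensation of this aldehyde with 2 (KOH, EtOH, rt) gives the flavone-bearing E chalcone F3.
- I2 (cat.) in DMSO at 120 °C closes the second flavone to 5-O,7''-O,4'''-O-tribenzylneocryptomerin F4.
- Hydrogenolysis under the conditions of step 10 removes all three benzyl groups and gives 15.

2. Step 7.
- What may go wrong: O-acylation instead of C-acylation, conjugate addition of pyridine or of the enolate to the alkynoyl chloride, and deacetylation of the tricarbonyl product during work-up.
- Fallback (sets out from 10, comes back at 12; bypasses 9 and 11): the pyranone is assembled by an acylketene addition–elimination instead of an ynone cyclisation.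
- Compound 10 is condensed with pyrrolidine (toluene, water separation) to methyl (E)-3-(pyrrolidin-1-yl)but-2-enoate F5.
- Meldrum's acid is C-acylated with purchased 4-benzyloxybenzoyl chloride (pyridine, CH2Cl2, 0 °C) to 5-[(4-benzyloxyphenyl)(hydroxy)methylidene]-2,2-dimethyl-1,3-dioxane-4,6-dione F6.
- Heating this acyl Meldrum's acid (used in excess) in toluene generates (4-benzyloxybenzoyl)ketene F7.
- The nucleophilic C2 of the enamino ester attacks the ketene carbon, the aroyl oxygen closes on the iminium carbon, and pyrrolidine is expelled to give 12.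

3. Step 3.
- What may go wrong: cleavage of the peri benzyl ether by HI at high temperature, electrophilic iodination of the electron-rich ring A, or a stall at the dihydro stage.
- Fallback (sets out from 4, comes back at 5): cyclisation and oxidation are separated, so no HI is ever present.
- Compound 4 is isomerised by oxa-Michael closure (NaOAc, EtOH, reflux) to racemic [4-(5-benzyloxy-7-methoxy-4-oxochroman-2-yl)phenoxy]acetic acid F8.
- This flavanone is dehydrogenated with DDQ in refluxing dioxane to 5.

Further compounds
F1 | step 9 | 7-benzyloxy-2-(4-benzyloxyphenyl)-5,6-dihydroxy-4H-chromen-4-one (7,4'-di-O-benzylscutellarein) | O=c1cc(-c2ccc(OCc3ccccc3)cc2)oc2cc(OCc3ccccc3)c(O)c(O)c12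
F2 | step 9 | 4-{[7-benzyloxy-2-(4-benzyloxyphenyl)-5-hydroxy-4-oxo-4H-chromen-6-yl]oxy}benzaldehyde | O=Cc1ccc(Oc2c(O)c3c(=O)cc(-c4ccc(OCc5ccccc5)cc4)oc3cc2OCc2ccccc2)cc1
F3 | step 9 | (E)-chalcone from F2 and 2 | COc1cc(O)c(C(=O)/C=C/c2ccc(Oc3c(O)c4c(=O)cc(-c5ccc(OCc6ccccc6)cc5)oc4cc3OCc3ccccc3)cc2)c(OCc2ccccc2)c1
F4 | step 9 | 5-O,7''-O,4'''-O-tribenzylneocryptomerin | COc1cc(OCc2ccccc2)c2c(=O)cc(-c3ccc(Oc4c(O)c5c(=O)cc(-c6ccc(OCc7ccccc7)cc6)oc5cc4OCc4ccccc4)cc3)oc2c1
F5 | step 7 | methyl (E)-3-(pyrrolidin-1-yl)but-2-enoate | COC(=O)/C=C(/N1CCCC1)C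
F6 | step 7 | 5-[(4-benzyloxyphenyl)(hydroxy)methylidene]-2,2-dimethyl-1,3-dioxane-4,6-dione | CC1(C)OC(=O)C(=C(O)c2ccc(OCc3ccccc3)cc2)C(=O)O1
F7 | step 7 | (4-benzyloxybenzoyl)ketene (transient) | O=C=CC(=O)c1ccc(OCc2ccccc2)cc1
F8 | step 3 | [4-(5-benzyloxy-7-methoxy-4-oxochroman-2-yl)phenoxy]acetic acid (racemic) | OC(=O)COc1ccc(C2CC(=O)c3c(OCc4ccccc4)cc(OC)cc3O2)cc1
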